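The earlier runs and the new flask were generated by integration for substances that don't exist.

Late times are the question here: the readings stop at 12.0 min, and the flasks are asked about at 1.0 h, so the end has to be reckoned from a rate.

| flask | substrate | reagent | free catalyst | remark | time |
|---|---|---|---|---|---|
| Friday's | 0.010 M | 0.030 M | 0.094 mM | run made earlier |  |
| Wednesday's | 0.010 M | 0.030 M | 0.070 mM | run made earlier |  |
| spring | 0.010 M | 0.0300 M | 0.14 mM |  | 1.0 h |
| midnight | 0.015 M | 0.0300 M | 0.14 mM |  | 1.0 h |
| winter | 0.020 M | 0.0300 M | 0.14 mM |  | 1.0 h |
| noon | 0.030 M | 0.0300 M | 0.14 mM |  | 1.0 h |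
| autumn | 0.050 M | 0.0300 M | 0.14 mM |  | 1.0 h |

- Friday's (time / min: target / %): 1.00: 7.6; 1.33: 9.7; 2.00: 13.8; 3.00: 21.1; 5.00: 33.1; 8.00: 47.8; 12.0: 63.3
- Wednesday's (time / min: target / %): 1.00: 5.6; 1.33: 7.2; 2.00: 10.8; 3.00: 15.9; 5.00: 25.0; 8.00: 37.6; 12.0: 51.7

(standard deviation of a reading: 0.3 percentage points)

- "hardly changes" means that all values lie within two and a half points (for a concentration: within two and a half percent of the largest)

1. [target] at the end for spring, midnight, winter, noon, autumn, in this order
2. how the row runs (falls all the way / hardly changes / falls, then rises / rises, then falls / rises all the way)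

Both earlier runs look pseudo-first-order in substrate, and the constant follows from the last reading of each:

k(Friday's) = 0.0835 min⁻¹; k(Wednesday's) = 0.0606 min⁻¹

Their ratio, 1.38, stands close to the ratio of catalyst charges, 1.34, so k is scaled with free catalyst:

k(new flasks) = 0.124 min⁻¹

The carried quantity is the count of lives, k times the time, each life dividing the rate by e:

lives in the hour = 7.46

In spring the rate starts at 1.24 mM min⁻¹. In this reckoning the fall of substrate slows it by a factor of 1737 over the hour. Friday's first-reading constant, 0.0790 min⁻¹, against the last gives a factor of 1.06, so Friday's readings show no second slowing. Spring should therefore keep 0.0576 % of its substrate.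

The zero of the scale is noon, with substrate and reagent charged equal. Taking one reagent per substrate, an assumption, reagent is the limiting reagent beyond it, and autumn reaches that limit after

lives needed = 0.916

which is fewer than the hour offers, if k, read at the substrate charge of the earlier runs, holds in autumn. This reckoning therefore puts autumn's target at 0.0300 M.

The forecast gives 0.01 M, 0.015 M, 0.0198 M, 0.028 M, 0.03 M, and rises all the way, in its words: “Nothing shows the target being destroyed, so the row rises, then flattens.”

The flasks give 0.00981 M, 0.0146 M, 0.0191 M, 0.0271 M, 0.0254 M: rises, then falls.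

    reagent + free catalyst → catalyst intermediate A (k = 3000 M⁻¹ min⁻¹)
    catalyst intermediate A ⇌ by-product + catalyst intermediate B (K = 0.0200 M, k = 210 min⁻¹)
    catalyst intermediate B ⇌ catalyst intermediate C (K = 70.0, k = 1700 min⁻¹)
    substrate + catalyst intermediate C → catalyst intermediate D (k = 1200 M⁻¹ min⁻¹)
    catalyst intermediate D → free catalyst + target (k = 48.0 min⁻¹)
    target + catalyst intermediate C → spent catalyst (k = 3.00 M⁻¹ min⁻¹)
    target + free catalyst ⇌ isomer of the product + free catalyst, rate k7*[free catalyst]*[target] forward; the back reaction follows from the equilibrium constant (K = 0.510, k = 43.0 M⁻¹ min⁻¹)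

Spring ends with substrate at 0.49 % of its charge, which is 5.32 lives against the reckoned 7.46, and winter ends with substrate at 2.81 % of its charge, which is 3.57 lives; at 1.00 h spring's spent catalyst is 76.6 % of the catalyst charged, and winter's spent catalyst is 91.9 %.

At the end of autumn, substrate stands at 40.1 % of its charge, which is 0.914 lives against the 0.916 reckoned. At 1.00 h in autumn, reagent stands at 0 % of its own charge and free catalyst at 72.4 % of the catalyst charged. Autumn's isomer of the product, in percent of the substrate charged, is 9.03 % at 1.00 h and 20.2 % at 10.0 h, when autumn's target is 39.6 % of the substrate charged.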